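Everything rests on the 1,3-relationship of the lactone oxygen on C4 and the peroxide oxygen on C6 (across C5), and on C3–O lying β to the lactone carbonyl C1. C4–O and an activated C6 are stored in one strained ring, a 2,2,4,4-tetrasubstituted oxetane (C4–O–C6) bearing a (Z)-acrylate on C4. Hydrogen peroxide opens it at C6 with inversion. The released C4 hydroxyl closes the butenolide, and the C6 hydroperoxide then adds to C3, closing the 1,2-dioxane last. One operation installs O–O, both heterocycles, C6 and C3. C8 comes from (R)-citronellic acid; C6 and C4 from two catalyst-controlled epoxidations. Numbering: C1 lactone C=O, C2 CH2, C3 CH–OO, C4 CMe–O, C5 CH2, C6 CMe–OO, C8 CHMe.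

Key step: step 13

Assumption: the ligand antipode written in step 7 follows the usual sense of induction for alkyl methyl ketones. If a test reaction shows the opposite sense, the mirror-image ligand is used. In step 9, the ligand antipode that leads to 13 is assigned by a test reaction.

Step 1
Reactants: 1 styrene; 2 pent-4-en-1-ol
Product: 3 (E)-5-phenylpent-4-en-1-ol
Conditions: (H2IMes)(PCy3)Cl2Ru=CHPh (2 mol %), styrene (2 equiv), CH2Cl2, 40 °C
Reagents that add atoms: none
Why: Olefin cross-metathesis of a styrene with an unhindered terminal alkene favours the cross product and, being under thermodynamic control, should give the conjugated E alkene almost exclusively.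

Step 2
Reactants: 3 (E)-5-phenylpent-4-en-1-ol
Product: 4 1-phenyl-5-{[(4E)-5-phenylpent-4-en-1-yl]sulfanyl}-1H-tetrazole
Conditions: 1-phenyl-1H-tetrazole-5-thiol, PPh3, DIAD, THF, 0 °C → rt
Reagents that add atoms: 1-phenyl-1H-tetrazole-5-thiol, Sc1nnnn1-c1ccccc1
Why: Mitsunobu reaction, in which the primary alcohol is activated as its oxyphosphonium salt and displaced (SN2) by the acidic heteroaryl thiol without touching the styrenyl alkene.

Step 3
Reactants: 4 1-phenyl-5-{[(4E)-5-phenylpent-4-en-1-yl]sulfanyl}-1H-tetrazole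
Product: 5 1-phenyl-5-{[(4E)-5-phenylpent-4-en-1-yl]sulfonyl}-1H-tetrazole
Conditions: (NH4)6Mo7O24·4H2O (10 mol %), 30 % aq H2O2 (5 equiv), EtOH, 0 °C → rt
Reagents that add atoms: hydrogen peroxide, OO
Why: Molybdate-catalysed oxidation of sulfide to sulfone is much faster than epoxidation of a 1,2-disubstituted styrenyl alkene, so the sulfone needed for the Julia–Kocienski olefination should form cleanly.

Step 4
Reactants: 6 (R)-citronellic acid
Product: 7 (4R)-4,8-dimethylnon-7-en-2-one
Conditions: MeLi (2.2 equiv), Et2O, 0 °C → rt; then H2O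
Reagents that add atoms: methyllithium, [Li]C
Why: Organolithium ketone synthesis, in which MeLi adds to the lithium carboxylate and stops at the dilithio gem-diolate that collapses to the methyl ketone only on work-up; C8 comes from the chiral pool, is β to the carbonyl and is not touched.

Step 5
Reactants: 7 (4R)-4,8-dimethylnon-7-en-2-one
Product: 9 (4R)-4-methyl-6-oxoheptanal, via secondary ozonide 8 (not isolated)
Conditions: O3, CH2Cl2, −78 °C; then Me2S, −78 °C → rt
Reagents that add atoms: ozone, [O-][O+]=O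
Why: Ozonolysis with reductive work-up cleaves the only C=C bond and unmasks C11 as the aldehyde, the ketone being inert.

Step 6
Reactants: 5 1-phenyl-5-{[(4E)-5-phenylpent-4-en-1-yl]sulfonyl}-1H-tetrazole; 9 (4R)-4-methyl-6-oxoheptanal
Product: 10 (4R,7E,11E)-4-methyl-12-phenyldodeca-7,11-dien-2-one
Conditions: 5, KHMDS (1.05 equiv), DME, −60 °C, 30 min; then 9, −60 °C → rt
Reagents that add atoms: none
Why: Julia–Kocienski olefination, in which the pre-metalated phenyltetrazolyl sulfone adds to the aldehyde far faster than to the methyl ketone and the addition/Smiles/elimination sequence should give the E C11=C12 alkene.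

Step 7
Reactants: 10 (4R,7E,11E)-4-methyl-12-phenyldodeca-7,11-dien-2-one
Product: 11 (2S)-2-methyl-2-[(2R,5E,9E)-2-methyl-10-phenyldeca-5,9-dien-1-yl]oxirane
Conditions: Me3S(O)I, NaH, THF (ylide pre-formed); La–Li3–tris[(S)-binaphthoxide] (5 mol %), [2,4,6-(MeO)3C6H2]3P=O (5 mol %), 5 Å MS, THF, rt
Reagents that add atoms: trimethylsulfoxonium iodide, C[S+](C)(C)=O.[I-]
Why: Catalytic asymmetric Corey–Chaykovsky epoxidation, in which the La/Li binaphthoxide binds ketone and ylide together, tells CH3 from CH2R and should deliver CH2 (C5) to the Re face, setting C6 as S independently of the remote C8 centre.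

Step 8
Reactants: 11 (2S)-2-methyl-2-[(2R,5E,9E)-2-methyl-10-phenyldeca-5,9-dien-1-yl]oxirane
Product: 12 (4S,6R,9E,13E)-2,4,6-trimethyl-14-phenyltetradeca-1,9,13-trien-4-ol
Conditions: CH2=C(CH3)MgBr (2 equiv), CuI (10 mol %), THF, −30 → 0 °C; then H2O
Reagents that add atoms: isopropenylmagnesium bromide, CC(=C)[Mg]Br
Why: Copper-catalysed SN2 opening of the 2,2-disubstituted epoxide by the alkenyl Grignard reagent occurs at the unhindered CH2 (C5), so the C6–O bond and its configuration are retained.

Step 9
Reactants: 12 (4S,6R,9E,13E)-2,4,6-trimethyl-14-phenyltetradeca-1,9,13-trien-4-ol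
Product: 13 (2S,4R,7E,11E)-2,4-dimethyl-1-[(2R)-2-methyloxiran-2-yl]-12-phenyldodeca-7,11-dien-2-ol
Conditions: Hf(OtBu)4 (10 mol %), bis-hydroxamic acid (BHA) ligand (12 mol %, antipode chosen for the R configuration at C4), cumene hydroperoxide (1.5 equiv), 4 Å MS, toluene, 0 °C
Reagents that add atoms: cumene hydroperoxide, CC(C)(OO)c1ccccc1
Why: Hydroxyl-directed catalytic asymmetric epoxidation, in which only the alkene held at the metal by the C6 alkoxide (C3=C4) is oxidised, the chain alkenes having no directing group, and the C2-symmetric ligand rather than the substrate (CH3 and CH2R on C6 are alike) should fix C4 as R.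

Step 10
Reactants: 13 (2S,4R,7E,11E)-2,4-dimethyl-1-[(2R)-2-methyloxiran-2-yl]-12-phenyldodeca-7,11-dien-2-ol
Product: 14 {(2S,4S)-2,4-dimethyl-4-[(2R,5E,9E)-2-methyl-10-phenyldeca-5,9-dien-1-yl]oxetan-2-yl}methanol (the two ring methyl groups cis)
Conditions: CSA (5 mol %), CH2Cl2, −40 → −10 °C; Et3N quench
Reagents that add atoms: none
Why: Acid-induced homo-Payne-type rearrangement (4-exo-tet epoxide opening), in which the C6 hydroxyl attacks the protonated epoxide from the rear at its tertiary carbon C4, helped by the gem-dialkyl effect at C4 and C6; this inverts C4 (to S), keeps C6–O and frees C3 as CH2OH.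

Step 11
Reactants: 14 {(2S,4S)-2,4-dimethyl-4-[(2R,5E,9E)-2-methyl-10-phenyldeca-5,9-dien-1-yl]oxetan-2-yl}methanol
Product: 15 (2S,4S)-2,4-dimethyl-4-[(2R,5E,9E)-2-methyl-10-phenyldeca-5,9-dien-1-yl]oxetane-2-carbaldehyde
Conditions: TPAP (5 mol %), NMO (1.5 equiv), 4 Å MS, CH2Cl2, rt
Reagents that add atoms: none
Why: Ley–Griffith oxidation under neutral conditions takes the neopentyl-type primary alcohol to the non-enolisable aldehyde without acid that could open the oxetane and without touching the alkenes.

Step 12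
Reactants: 15 (2S,4S)-2,4-dimethyl-4-[(2R,5E,9E)-2-methyl-10-phenyldeca-5,9-dien-1-yl]oxetane-2-carbaldehyde
Product: 16 methyl (2Z)-3-{(2S,4S)-2,4-dimethyl-4-[(2R,5E,9E)-2-methyl-10-phenyldeca-5,9-dien-1-yl]oxetan-2-yl}prop-2-enoate
Conditions: (CF3CH2O)2P(O)CH2CO2Me, KHMDS, 18-crown-6, THF, −78 °C
Reagents that add atoms: methyl 2-[bis(2,2,2-trifluoroethoxy)phosphoryl]acetate, COC(=O)CP(=O)(OCC(F)(F)F)OCC(F)(F)F
Why: Still–Gennari olefination, in which the electron-poor phosphonate under dissociating conditions eliminates under kinetic control and should give the Z-enoate needed for the later lactonisation, the oxetane being stable to base.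

Step 13
Reactants: 16 methyl (2Z)-3-{(2S,4S)-2,4-dimethyl-4-[(2R,5E,9E)-2-methyl-10-phenyldeca-5,9-dien-1-yl]oxetan-2-yl}prop-2-enoate
Product: 19 target peroxylactone (3S,4S,6R,8R; cis-fused 1,2-dioxane/γ-lactone), via hydroperoxy hydroxy ester 17 (not isolated), via hydroperoxy butenolide 18 (not isolated)
Conditions: anhydrous H2O2 in Et2O (10 equiv), TMSOTf (10 mol %), −40 → 0 °C; then Et3N, CF3CH2OH, rt, one pot
Reagents that add atoms: hydrogen peroxide, OO
Why: The acid activates the oxetane oxygen and H2O2 attacks C6 from the rear in a loose SN2 process driven by release of the four-membered-ring strain, giving 17; this is the known acid-catalysed perhydrolysis of tertiary oxetanes, coupled here to the known hydroperoxide/butenolide oxa-Michael cyclisation. The freed C4 hydroxyl is acylated by the Z-ester (5-exo-trig addition–elimination, loss of MeOH) to give butenolide 18, and after addition of Et3N the C6 peroxy anion adds to C3 in a 6-exo-trig oxa-Michael reaction followed by protonation at C2, so the 1,2-dioxane is the last ring to close. C6 (R) is set by inversion of the (6S)-oxetane carbon, C4 (S) is a spectator because its C–O bond is never broken, and C3 (S) is dictated by the tether C4–C5–C6, which lets the peroxide reach only the butenolide face cis to C5, that is, only the cis-fused bicycle. The step needs cleavage of C6–O and not of C4–O, which is secured because positive charge builds up easily at the trialkyl carbon C6 but is disfavoured at C4, which carries the electron-poor acrylate. It also needs the C11=C12 and styrenyl alkenes to survive, which is secured because no radicals, metal hydrides or electrophilic oxidants are present. Base is withheld until lactonisation is complete so that the hydroperoxide cannot add to the open-chain enoate first.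

Compound list
1 | styrene | C=Cc1ccccc1 | starting material
2 | pent-4-en-1-ol | C=CCCCO | starting material
3 | (E)-5-phenylpent-4-en-1-ol | OCCC/C=C/c1ccccc1 | intermediate
4 | 1-phenyl-5-{[(4E)-5-phenylpent-4-en-1-yl]sulfanyl}-1H-tetrazole | c1ccccc1/C=C/CCCSc1nnnn1-c1ccccc1 | intermediate
5 | 1-phenyl-5-{[(4E)-5-phenylpent-4-en-1-yl]sulfonyl}-1H-tetrazole | O=S(=O)(CCC/C=C/c1ccccc1)c1nnnn1-c1ccccc1 | intermediate
6 | (R)-citronellic acid, (3R)-3,7-dimethyloct-6-enoic acid | C[C@H](CCC=C(C)C)CC(=O)O | starting material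
7 | (4R)-4,8-dimethylnon-7-en-2-one | C[C@H](CCC=C(C)C)CC(C)=O | intermediate
8 | secondary ozonide (1,2,4-trioxolane) of 7 | C[C@H](CCC1OOC(C)(C)O1)CC(C)=O | intermediate
9 | (4R)-4-methyl-6-oxoheptanal | C[C@H](CCC=O)CC(C)=O | intermediate
10 | (4R,7E,11E)-4-methyl-12-phenyldodeca-7,11-dien-2-one | C[C@H](CC/C=C/CC/C=C/c1ccccc1)CC(C)=O | intermediate
11 | (2S)-2-methyl-2-[(2R,5E,9E)-2-methyl-10-phenyldeca-5,9-dien-1-yl]oxirane | C[C@H](CC/C=C/CC/C=C/c1ccccc1)C[C@@]1(C)CO1 | intermediate
12 | (4S,6R,9E,13E)-2,4,6-trimethyl-14-phenyltetradeca-1,9,13-trien-4-ol | C[C@H](CC/C=C/CC/C=C/c1ccccc1)C[C@](C)(O)CC(C)=C | intermediate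
13 | (2S,4R,7E,11E)-2,4-dimethyl-1-[(2R)-2-methyloxiran-2-yl]-12-phenyldodeca-7,11-dien-2-ol | C[C@H](CC/C=C/CC/C=C/c1ccccc1)C[C@](C)(O)C[C@]1(C)CO1 | intermediate
14 | {(2S,4S)-2,4-dimethyl-4-[(2R,5E,9E)-2-methyl-10-phenyldeca-5,9-dien-1-yl]oxetan-2-yl}methanol | C[C@H](CC/C=C/CC/C=C/c1ccccc1)C[C@@]1(C)C[C@@](C)(CO)O1 | intermediate
15 | (2S,4S)-2,4-dimethyl-4-[(2R,5E,9E)-2-methyl-10-phenyldeca-5,9-dien-1-yl]oxetane-2-carbaldehyde | C[C@H](CC/C=C/CC/C=C/c1ccccc1)C[C@@]1(C)C[C@@](C)(C=O)O1 | intermediate
16 | methyl (2Z)-3-{(2S,4S)-2,4-dimethyl-4-[(2R,5E,9E)-2-methyl-10-phenyldeca-5,9-dien-1-yl]oxetan-2-yl}prop-2-enoate | C[C@H](CC/C=C/CC/C=C/c1ccccc1)C[C@@]1(C)C[C@@](C)(/C=C\C(=O)OC)O1 | intermediate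
17 | methyl (2Z,4S,6R,8R,11E,15E)-6-hydroperoxy-4-hydroxy-4,6,8-trimethyl-16-phenylhexadeca-2,11,15-trienoate | C[C@H](CC/C=C/CC/C=C/c1ccccc1)C[C@@](C)(OO)C[C@](C)(O)/C=C\C(=O)OC | intermediate
18 | (5S)-5-[(2R,4R,7E,11E)-2-hydroperoxy-2,4-dimethyl-12-phenyldodeca-7,11-dien-1-yl]-5-methylfuran-2(5H)-one | C[C@H](CC/C=C/CC/C=C/c1ccccc1)C[C@@](C)(OO)C[C@]1(C)OC(=O)C=C1 | intermediate
19 | target, cis-fused 1,2-dioxane/γ-lactone (3S,4S,6R,8R) | C[C@H](CC/C=C/CC/C=C/c1ccccc1)C[C@]1(C)C[C@]2(C)OC(=O)C[C@@H]2OO1 | target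

Total step count: 13. Longest linear sequence: 11 (steps 1–3 and 6–13; 10 steps from citronellic acid).

Steps most likely to fail

Step 13. Full ionisation may take over from rear-side attack, which would erode the configuration at C6, lose a proton to give alkenes or let the C11=C12 alkene capture the cation. Cleavage at C4–O may also compete. The fallback gives up strain release and brings the peroxide in by oxymercuration; it sets out from 16 and comes back at 19.
- Treating 16 with catalytic TsOH in CH2Cl2 ionises C6–O, loses a proton and lactonises to the exo-methylene butenolide F1.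
- Markovnikov hydroperoxymercuration (Hg(OAc)2, H2O2, THF) is much faster for a 1,1-disubstituted alkene than for trans-1,2-disubstituted ones and gives the β-acetoxymercurio hydroperoxide F2.
- Et3N in CF3CH2OH closes the dioxane to the mercurated peroxylactone F3, epimeric at C6.
- Reductive demercuration (NaBH4, aq NaOH, 0 °C) should give 19 together with the 6-epimeric peroxylactone F4, which is removed by chromatography.

Step 10. The activated epoxide may undergo a 1,2-hydride shift, close 5-endo at C3, scramble at C4 through an SN1 pathway, or the acid-sensitive oxetane may re-open. The fallback avoids the oxetane; it sets out from 12 and comes back at 19.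
- Epoxidation of 12 with the mirror image of the BHA ligand chosen in step 9 gives the (4S)-epoxy alcohol F5.
- Dilithiated (phenylselanyl)acetic acid opens F5 at C3 with retention at C4, and acidic work-up lactonises to the α-selanyl lactone F6.
- Oxidation with H2O2 at 0 °C and selenoxide syn-elimination give the hydroxy butenolide F7.
- Dehydration with methyl N-(triethylammoniosulfonyl)carbamate gives the exo-methylene butenolide F1, which is carried on through F2 and F3 as described above.

Step 9. Facial selectivity may be poor or conversion low, because the tertiary carbinol is hindered and the 1,1-disubstituted alkene offers little bias. The fallback makes C4 from a ketone instead of an alkene; it sets out from 11 and comes back at 13.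
- 2-Lithio-2-methyl-1,3-dithiane opens 11 at C5 to the hydroxy dithiane F8.
- MeI and CaCO3 in aqueous MeCN unmask the β-hydroxy methyl ketone F9.
- A second La/Li-binaphthoxide-catalysed Corey–Chaykovsky epoxidation of this methyl ketone, with the ligand chosen for (4R), gives 13.

Further compounds
F1 | step 13 | (5S)-5-methyl-5-[(4R,7E,11E)-4-methyl-2-methylidene-12-phenyldodeca-7,11-dien-1-yl]furan-2(5H)-one | C[C@H](CC/C=C/CC/C=C/c1ccccc1)CC(=C)C[C@]1(C)OC(=O)C=C1
F2 | step 13 | β-acetoxymercurio hydroperoxide of F1 (C6 epimers) | C[C@H](CC/C=C/CC/C=C/c1ccccc1)CC(C[Hg]OC(C)=O)(OO)C[C@]1(C)OC(=O)C=C1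
F3 | step 13 | 6-(acetoxymercuriomethyl) peroxylactone (C6 epimers) | C[C@H](CC/C=C/CC/C=C/c1ccccc1)CC1(C[Hg]OC(C)=O)C[C@]2(C)OC(=O)C[C@@H]2OO1
F4 | step 13 | 6-epimer of 19 (3S,4S,6S,8R) | C[C@H](CC/C=C/CC/C=C/c1ccccc1)C[C@@]1(C)C[C@]2(C)OC(=O)C[C@@H]2OO1
F5 | step 10 | (2S,4R,7E,11E)-2,4-dimethyl-1-[(2S)-2-methyloxiran-2-yl]-12-phenyldodeca-7,11-dien-2-ol | C[C@H](CC/C=C/CC/C=C/c1ccccc1)C[C@](C)(O)C[C@@]1(C)CO1
F6 | step 10 | α-(phenylselanyl)-γ-lactone with free C6 hydroxyl | C[C@H](CC/C=C/CC/C=C/c1ccccc1)C[C@](C)(O)C[C@@]1(C)CC([Se]c2ccccc2)C(=O)O1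
F7 | step 10 | (5S)-5-[(2S,4R,7E,11E)-2-hydroxy-2,4-dimethyl-12-phenyldodeca-7,11-dien-1-yl]-5-methylfuran-2(5H)-one | C[C@H](CC/C=C/CC/C=C/c1ccccc1)C[C@](C)(O)C[C@]1(C)OC(=O)C=C1
F8 | step 9 | (2S,4R,7E,11E)-2,4-dimethyl-1-(2-methyl-1,3-dithian-2-yl)-12-phenyldodeca-7,11-dien-2-ol | C[C@H](CC/C=C/CC/C=C/c1ccccc1)C[C@](C)(O)CC1(C)SCCCS1
F9 | step 9 | (4S,6R,9E,13E)-4-hydroxy-4,6-dimethyl-14-phenyltetradeca-9,13-dien-2-one | C[C@H](CC/C=C/CC/C=C/c1ccccc1)C[C@](C)(O)CC(C)=O
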